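**Retrosynthetic overview**

1. Daphnodorin D2 is apigenin whose C3 carries C8 of (2S)-4',5,7-trihydroxyflavan. The last skeletal disconnection is a formal retro-[4+2] of the flavan pyran ring (bonds O1–C2 and C3–C4) into an o-quinone methide of the phloroglucinol ring and 4-vinylphenol.
2. Enabling feature: in the flavan pyran ring, O1 (on C8a) and the benzylic C4 (on C4a) are ortho neighbours on the arene, which is an o-quinone methide retron. C2 carries a 4-hydroxyphenyl ring, so C2–C3 is 4-vinylphenol; its para OH polarises the alkene and lets O1–C2 form by oxa-1,6-addition to a p-quinone methide under a chiral phosphoric acid.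
3. The precursor is a 3-arylflavone with a salicyl alcohol unit whose only free phenol is the future O1. It comes from Negishi coupling of C3-zincated tri-O-benzylapigenin with 4,6-bis(benzyloxy)-3-iodo-2-(methoxymethoxy)benzaldehyde, then MOM removal and aldehyde reduction.
4. Ring order: flavone rings A, C and B are bought as apigenin; the other arenes come from 3,5-bis(benzyloxy)phenol and 4-acetoxystyrene. The flavan pyran ring is the only ring built and is closed last; hydrogenolysis of five benzyl ethers ends the route.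

Key step: step 9

Assumption: the SMILES defines only C2 (S); the hindered biaryl axis between flavone C3 and flavan C8 is not defined in it and is not controlled here, so if rotation about it is slow the (2S) rotamers would be separated or equilibrated at the end.

**Route**

Step 1
Reactants: 1 apigenin; 2 benzyl bromide
Product: 3 5,7-bis(benzyloxy)-2-[4-(benzyloxy)phenyl]-4H-chromen-4-one (tri-O-benzylapigenin)
Conditions: BnBr (4.5 equiv), K2CO3, DMF, 80 °C
Reagents that add atoms: benzyl bromide (2), BrCc1ccccc1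
Why: Williamson etherification of all three phenols, the chelated 5-OH needing the excess and the heat; benzyl ethers should survive the zinc amide, acid and hydride and leave at the end under neutral hydrogenolysis.

Step 2
Reactants: 4 3,5-bis(benzyloxy)phenol; 5 paraformaldehyde
Product: 6 4,6-bis(benzyloxy)-2-hydroxybenzaldehyde
Conditions: (CH2O)n, MgCl2, Et3N, MeCN, reflux
Reagents that add atoms: paraformaldehyde (5), C=O
Why: Magnesium-mediated ortho-formylation (Casnati–Skattebøl reaction), in which the magnesium phenoxide delivers formaldehyde only ortho to the free OH and a second formaldehyde oxidises the benzylic alkoxide to the aldehyde.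

Step 3
Reactants: 6 4,6-bis(benzyloxy)-2-hydroxybenzaldehyde; 7 benzyltrimethylammonium dichloroiodate
Product: 8 4,6-bis(benzyloxy)-2-hydroxy-3-iodobenzaldehyde
Conditions: BnMe3N·ICl2 (1.05 equiv), CaCO3, CH2Cl2–MeOH, rt
Reagents that add atoms: benzyltrimethylammonium dichloroiodate (7), C[N+](C)(C)Cc1ccccc1.Cl[I-]Cl
Why: Electrophilic aromatic iodination, expected at C3 (ortho to the chelated OH) rather than C5 (between two benzyloxy groups), as is usual for chelated 2-hydroxy-4,6-dialkoxyaryl carbonyl compounds; this puts the coupling handle next to the one oxygen that becomes O1.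

Step 4
Reactants: 8 4,6-bis(benzyloxy)-2-hydroxy-3-iodobenzaldehyde; 9 chloromethyl methyl ether
Product: 10 4,6-bis(benzyloxy)-3-iodo-2-(methoxymethoxy)benzaldehyde
Conditions: NaH, DMF, 0 °C; then MOMCl
Reagents that add atoms: chloromethyl methyl ether (9), COCCl
Why: O-alkylation of the sodium phenoxide (Williamson type); the MOM acetal masks the acidic OH for the organozinc coupling and keeps this oxygen distinct from the benzylated ones.

Step 5
Reactants: 3 tri-O-benzylapigenin; 10 4,6-bis(benzyloxy)-3-iodo-2-(methoxymethoxy)benzaldehyde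
Product: 12 4,6-bis(benzyloxy)-3-{5,7-bis(benzyloxy)-2-[4-(benzyloxy)phenyl]-4-oxo-4H-chromen-3-yl}-2-(methoxymethoxy)benzaldehyde, via 3-flavonylzinc chloride 11 (not isolated)
Conditions: 3 (1.2 equiv), TMPZnCl·LiCl (TMP = 2,2,6,6-tetramethylpiperidide), THF, 25 °C; then 10, Pd2(dba)3 (2.5 mol %), RuPhos (10 mol %), THF, 60 °C
Reagents that add atoms: none
Why: Carbonyl-directed zincation of the chromone at C3 followed by Negishi coupling; a bulky dialkylbiarylphosphine on zerovalent palladium is a known answer to tetra-ortho-substituted biaryl bonds, and the arylzinc should leave the hindered, electron-rich aldehyde untouched.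

Step 6
Reactants: 12 MOM-protected biaryl aldehyde
Product: 13 4,6-bis(benzyloxy)-3-{5,7-bis(benzyloxy)-2-[4-(benzyloxy)phenyl]-4-oxo-4H-chromen-3-yl}-2-hydroxybenzaldehyde
Conditions: 3 M aq. HCl, THF, 50 °C
Reagents that add atoms: none
Why: Acid hydrolysis of the MOM acetal, done at the aldehyde oxidation level where the ring is deactivated and no benzylic cation can form; benzyl ethers and the flavone are inert.

Step 7
Reactants: 13 biaryl salicylaldehyde
Product: 14 5,7-bis(benzyloxy)-3-[4,6-bis(benzyloxy)-2-hydroxy-3-(hydroxymethyl)phenyl]-2-[4-(benzyloxy)phenyl]-4H-chromen-4-one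
Conditions: NaBH4, THF–MeOH, 0 °C, short contact; pH 7 buffer; used crude
Reagents that add atoms: none
Why: Chemoselective hydride reduction of the aldehyde (the vinylogous-ester carbonyl of the flavone should not react at 0 °C); cold, brief treatment and a neutral quench are meant to prevent quinone methide formation from the phenoxide.

Step 8
Reactants: 15 4-acetoxystyrene
Product: 16 4-vinylphenol
Conditions: K2CO3 (0.2 equiv), MeOH, 0 °C; pH 6 buffer, extraction into toluene, used at once
Reagents that add atoms: none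
Why: Base-catalysed transesterification of the aryl acetate; the phenol is made fresh because it polymerises on storage.

Step 9
Reactants: 14 salicyl alcohol; 16 4-vinylphenol
Product: 19 5,7-bis(benzyloxy)-3-[(2S)-5,7-bis(benzyloxy)-2-(4-hydroxyphenyl)-3,4-dihydro-2H-chromen-8-yl]-2-[4-(benzyloxy)phenyl]-4H-chromen-4-one, via o-quinone methide 17 (not isolated), via p-quinone methide 18 (not isolated)
Conditions: the appropriate enantiomer of TRIP [3,3'-bis(2,4,6-triisopropylphenyl)-1,1'-binaphthyl-2,2'-diyl hydrogen phosphate] (10 mol %), 16 (3 equiv, slow addition), 4 Å MS, toluene–CH2Cl2, −20 °C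
Reagents that add atoms: none
Why: Proposed new method: the acid ionises the very electron-rich benzylic alcohol of 14 to o-quinone methide 17, which stays hydrogen-bonded to the chiral phosphate, and the β-carbon of 4-vinylphenol 16 (bound through its OH to the phosphoryl oxygen) adds to the methide carbon to form C4–C3 and p-quinone methide 18. The phenol oxygen of 18 then adds to the exocyclic carbon of the p-quinone methide (oxa-1,6-addition, 6-exo-trig), so the pyran ring closes in a formal inverse-electron-demand hetero-[4+2] sense with C–C bond formation leading. The closest known reaction types are chiral Brønsted acid-catalysed [4+2] cycloadditions of o-hydroxybenzyl alcohols with hydroxystyrenes and other styrenes, and enantioselective 1,6-additions of phenols to p-quinone methides formed in situ under the same acids; not yet shown is a methide carbon without substituent, which leaves C2 as the only stereocentre. C2 is set by the catalyst alone: the phosphate bridges the carbonyl of the p-quinone methide and the attacking phenol OH, and its 3,3'-aryl walls should leave one face of the exocyclic C2=C1' bond open; the TRIP enantiomer chosen is the one that delivers 2S, and the sense of induction has to be confirmed. Regioselectivity (O1 to the benzylic C2, CH2 to C3) follows from the push of the para oxygen of 16, and the choice of ring oxygen is secured by the substrate, since the only free phenol ortho to CH2OH is the one next to the flavonyl group while the other ortho and para oxygens are benzyl ethers. Aromatisation of ring B in the last bond formation makes the closure downhill and, under a weak acid at low temperature, should keep it from reversing.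

Step 10
Reactants: 19 penta-O-benzyl daphnodorin D2
Product: 20 daphnodorin D2
Conditions: H2 (1 atm), Pd(OH)2/C, THF–MeOH, rt
Reagents that add atoms: none
Why: Hydrogenolysis of five aryl benzyl ethers under neutral conditions, which avoids acid that could ionise the p-hydroxybenzylic C2–O1 bond and scramble C2; the tetrasubstituted chromone alkene and the flavan ring ether are expected to survive, as in flavone and flavan-3-ol debenzylations.

**Compound list**

1 | apigenin, 5,7-dihydroxy-2-(4-hydroxyphenyl)-4H-chromen-4-one | O=c1cc(-c2ccc(O)cc2)oc2cc(O)cc(O)c12 | starting material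
2 | benzyl bromide | BrCc1ccccc1 | starting material
3 | 5,7-bis(benzyloxy)-2-[4-(benzyloxy)phenyl]-4H-chromen-4-one | O=c1cc(-c2ccc(OCc3ccccc3)cc2)oc2cc(OCc3ccccc3)cc(OCc3ccccc3)c12 | intermediate
4 | 3,5-bis(benzyloxy)phenol | Oc1cc(OCc2ccccc2)cc(OCc2ccccc2)c1 | starting material
5 | paraformaldehyde (as formaldehyde) | C=O | starting material
6 | 4,6-bis(benzyloxy)-2-hydroxybenzaldehyde | O=Cc1c(O)cc(OCc2ccccc2)cc1OCc1ccccc1 | intermediate
7 | benzyltrimethylammonium dichloroiodate | C[N+](C)(C)Cc1ccccc1.Cl[I-]Cl | starting material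
8 | 4,6-bis(benzyloxy)-2-hydroxy-3-iodobenzaldehyde | O=Cc1c(O)c(I)c(OCc2ccccc2)cc1OCc1ccccc1 | intermediate
9 | chloromethyl methyl ether | COCCl | starting material
10 | 4,6-bis(benzyloxy)-3-iodo-2-(methoxymethoxy)benzaldehyde | O=Cc1c(OCOC)c(I)c(OCc2ccccc2)cc1OCc1ccccc1 | intermediate
11 | {5,7-bis(benzyloxy)-2-[4-(benzyloxy)phenyl]-4-oxo-4H-chromen-3-yl}zinc chloride | O=c1c([Zn]Cl)c(-c2ccc(OCc3ccccc3)cc2)oc2cc(OCc3ccccc3)cc(OCc3ccccc3)c12 | intermediate
12 | 4,6-bis(benzyloxy)-3-{5,7-bis(benzyloxy)-2-[4-(benzyloxy)phenyl]-4-oxo-4H-chromen-3-yl}-2-(methoxymethoxy)benzaldehyde | O=c1c(-c2c(OCOC)c(C=O)c(OCc3ccccc3)cc2OCc2ccccc2)c(-c2ccc(OCc3ccccc3)cc2)oc2cc(OCc3ccccc3)cc(OCc3ccccc3)c12 | intermediate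
13 | 4,6-bis(benzyloxy)-3-{5,7-bis(benzyloxy)-2-[4-(benzyloxy)phenyl]-4-oxo-4H-chromen-3-yl}-2-hydroxybenzaldehyde | O=c1c(-c2c(O)c(C=O)c(OCc3ccccc3)cc2OCc2ccccc2)c(-c2ccc(OCc3ccccc3)cc2)oc2cc(OCc3ccccc3)cc(OCc3ccccc3)c12 | intermediate
14 | 5,7-bis(benzyloxy)-3-[4,6-bis(benzyloxy)-2-hydroxy-3-(hydroxymethyl)phenyl]-2-[4-(benzyloxy)phenyl]-4H-chromen-4-one | O=c1c(-c2c(O)c(CO)c(OCc3ccccc3)cc2OCc2ccccc2)c(-c2ccc(OCc3ccccc3)cc2)oc2cc(OCc3ccccc3)cc(OCc3ccccc3)c12 | intermediate
15 | 4-acetoxystyrene | CC(=O)Oc1ccc(C=C)cc1 | starting material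
16 | 4-vinylphenol | C=Cc1ccc(O)cc1 | intermediate
17 | o-quinone methide: 3-[4,6-bis(benzyloxy)-3-methylidene-2-oxocyclohexa-4,6-dien-1-yl]-substituted tri-O-benzylapigenin (exocyclic CH2 on the carbon between C=O and C–OBn) | C=C1C(=O)C(-c2c(-c3ccc(OCc4ccccc4)cc3)oc3cc(OCc4ccccc4)cc(OCc4ccccc4)c3c2=O)=C(OCc2ccccc2)C=C1OCc1ccccc1 | intermediate
18 | p-quinone methide: 4-{2-[aryl]ethylidene}cyclohexa-2,5-dien-1-one, aryl = 4,6-bis(benzyloxy)-2-hydroxy-3-(tri-O-benzylapigenin-3-yl)phenyl | O=C1C=CC(=CCc2c(O)c(-c3c(-c4ccc(OCc5ccccc5)cc4)oc4cc(OCc5ccccc5)cc(OCc5ccccc5)c4c3=O)c(OCc3ccccc3)cc2OCc2ccccc2)C=C1 | intermediate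
19 | 5,7-bis(benzyloxy)-3-[(2S)-5,7-bis(benzyloxy)-2-(4-hydroxyphenyl)-3,4-dihydro-2H-chromen-8-yl]-2-[4-(benzyloxy)phenyl]-4H-chromen-4-one | O=c1c(-c2c(OCc4ccccc4)cc(OCc4ccccc4)c3c2O[C@H](c2ccc(O)cc2)CC3)c(-c2ccc(OCc3ccccc3)cc2)oc2cc(OCc3ccccc3)cc(OCc3ccccc3)c12 | intermediate
20 | daphnodorin D2, 5,7-dihydroxy-3-[(2S)-5,7-dihydroxy-2-(4-hydroxyphenyl)-3,4-dihydro-2H-chromen-8-yl]-2-(4-hydroxyphenyl)-4H-chromen-4-one | O=c1c(-c2c(O)cc(O)c3c2O[C@H](c2ccc(O)cc2)CC3)c(-c2ccc(O)cc2)oc2cc(O)cc(O)c12 | target

**Step count and risks**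

Total step count: 10. Longest linear sequence: 8 steps (steps 2, 3, 4, 5, 6, 7, 9, 10, from 3,5-bis(benzyloxy)phenol).

Steps most likely to fail:

1. Step 9 (proposed new method). What may go wrong: poor facial selectivity in the ring-closing oxa-1,6-addition, either because closure happens outside the chiral ion pair or because the catalyst is mismatched with one rotamer about the hindered biaryl axis; acid-induced oligomerisation of 4-vinylphenol; self-condensation of the quinone methide. The fallback uses known chemistry only, sets out from 13 and comes back to the route at 20. Claisen–Schmidt condensation of 13 with 4'-(benzyloxy)acetophenone (KOH, EtOH–THF, rt) should give the (E)-2-hydroxychalcone F1. Chemoselective hydrogenation of its C=C bond (H2, RhCl(PPh3)3, THF–EtOH) should give the dihydrochalcone F2 without loss of benzyl ethers. Corey–Bakshi–Shibata reduction with (S)-2-methyl-CBS-oxazaborolidine and BH3·SMe2 (excess for the free phenol) should give the (R)-carbinol F3. Mitsunobu cyclisation (PPh3, DIAD, THF, 0 °C) closes O1–C2 by 6-exo-tet displacement with inversion and should give the (2S)-hexabenzyl ether F4. Hydrogenolysis under the conditions of step 10 then gives 20. Here C2 rests on reagent-controlled ketone reduction and an SN2 ring closure.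

2. Step 5. What may go wrong: slow transmetalation and reductive elimination at the tetra-ortho-substituted axis, so that protodezincation and homocoupling take over; incomplete zincation at C3. The fallback reverses the polarity, sets out from 3 and 10 and comes back at 12. Lithiation of 3 at C3 (LDA, THF, −78 °C) and quench with I2 should give 5,7-bis(benzyloxy)-2-[4-(benzyloxy)phenyl]-3-iodo-4H-chromen-4-one F5. Miyaura borylation of 10 (B2pin2, PdCl2(dppf), KOAc, dioxane, 90 °C) should give the pinacol boronate F6. Suzuki–Miyaura coupling of F5 with F6 (Pd(OAc)2, SPhos, K3PO4, toluene–water, 90 °C) gives 12.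

3. Step 7. What may go wrong: loss of the benzylic oxygen from the phenoxide (quinone methide formation) followed by hydride addition, which is over-reduction to the methyl compound, or oligomerisation during isolation. The fallback changes the order of unmasking and the quinone methide precursor, sets out from 12 and comes back at 19. Reduction of 12 with NaBH4 while the phenol is still a MOM ether, so that no quinone methide can form, should give the benzylic alcohol F7. HCl in MeOH (rt, dilute) removes the MOM group and solvolyses the ionisable benzylic alcohol to the bench-stable o-hydroxybenzyl methyl ether F8. F8 then takes the place of 14 under the conditions of step 9 (5 Å MS, methanol lost instead of water) and gives 19.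

**Further compounds**

F1 | step 9 | (E)-3-{4,6-bis(benzyloxy)-3-[5,7-bis(benzyloxy)-2-(4-benzyloxyphenyl)-4-oxo-4H-chromen-3-yl]-2-hydroxyphenyl}-1-[4-(benzyloxy)phenyl]prop-2-en-1-one | O=C(/C=C/c1c(O)c(-c2c(-c3ccc(OCc4ccccc4)cc3)oc3cc(OCc4ccccc4)cc(OCc4ccccc4)c3c2=O)c(OCc2ccccc2)cc1OCc1ccccc1)c1ccc(OCc2ccccc2)cc1
F2 | step 9 | 3-{4,6-bis(benzyloxy)-3-[5,7-bis(benzyloxy)-2-(4-benzyloxyphenyl)-4-oxo-4H-chromen-3-yl]-2-hydroxyphenyl}-1-[4-(benzyloxy)phenyl]propan-1-one | O=C(CCc1c(O)c(-c2c(-c3ccc(OCc4ccccc4)cc3)oc3cc(OCc4ccccc4)cc(OCc4ccccc4)c3c2=O)c(OCc2ccccc2)cc1OCc1ccccc1)c1ccc(OCc2ccccc2)cc1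
F3 | step 9 | 5,7-bis(benzyloxy)-3-{4,6-bis(benzyloxy)-2-hydroxy-3-[(3R)-3-hydroxy-3-(4-benzyloxyphenyl)propyl]phenyl}-2-[4-(benzyloxy)phenyl]-4H-chromen-4-one | O[C@H](CCc1c(O)c(-c2c(-c3ccc(OCc4ccccc4)cc3)oc3cc(OCc4ccccc4)cc(OCc4ccccc4)c3c2=O)c(OCc2ccccc2)cc1OCc1ccccc1)c1ccc(OCc2ccccc2)cc1
F4 | step 9 | 5,7-bis(benzyloxy)-3-{(2S)-5,7-bis(benzyloxy)-2-[4-(benzyloxy)phenyl]-3,4-dihydro-2H-chromen-8-yl}-2-[4-(benzyloxy)phenyl]-4H-chromen-4-one | O=c1c(-c2c(OCc4ccccc4)cc(OCc4ccccc4)c3c2O[C@H](c2ccc(OCc4ccccc4)cc2)CC3)c(-c2ccc(OCc3ccccc3)cc2)oc2cc(OCc3ccccc3)cc(OCc3ccccc3)c12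
F5 | step 5 | 5,7-bis(benzyloxy)-2-[4-(benzyloxy)phenyl]-3-iodo-4H-chromen-4-one | O=c1c(I)c(-c2ccc(OCc3ccccc3)cc2)oc2cc(OCc3ccccc3)cc(OCc3ccccc3)c12
F6 | step 5 | 4,6-bis(benzyloxy)-2-(methoxymethoxy)-3-(4,4,5,5-tetramethyl-1,3,2-dioxaborolan-2-yl)benzaldehyde | O=Cc1c(OCOC)c(B2OC(C)(C)C(C)(C)O2)c(OCc2ccccc2)cc1OCc1ccccc1
F7 | step 7 | 5,7-bis(benzyloxy)-3-[4,6-bis(benzyloxy)-3-(hydroxymethyl)-2-(methoxymethoxy)phenyl]-2-[4-(benzyloxy)phenyl]-4H-chromen-4-one | O=c1c(-c2c(OCOC)c(CO)c(OCc3ccccc3)cc2OCc2ccccc2)c(-c2ccc(OCc3ccccc3)cc2)oc2cc(OCc3ccccc3)cc(OCc3ccccc3)c12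
F8 | step 7 | 5,7-bis(benzyloxy)-3-[4,6-bis(benzyloxy)-2-hydroxy-3-(methoxymethyl)phenyl]-2-[4-(benzyloxy)phenyl]-4H-chromen-4-one | O=c1c(-c2c(O)c(COC)c(OCc3ccccc3)cc2OCc2ccccc2)c(-c2ccc(OCc3ccccc3)cc2)oc2cc(OCc3ccccc3)cc(OCc3ccccc3)c12
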